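## Retrosynthetic overview

- The route rests on the tertiary α-ketol C6(=O)–C7(OH)(CH3) in the carbocycle (C4a, C5, C6, C7, C8, C8a). C6 is the carbonyl end of the vinylogous chain C6–C5=C4a–C4=C3–O2 that runs into the pyran ring. C6–C7 is therefore cut as an aldehyde–ketone benzoin: C6 acyl anion from a dienal, C7 methyl ketone.
- Target ⇐ acetylation of the 7,8-diol ⇐ desilylation of the 8-O-silyl α-ketol ⇐ carbene-catalysed closure of a pyran keto-dienal.
- Keto-dienal ⇐ two-carbon homologation of a 2,3-dihydro-4H-pyran-4-one (C4a carbonyl) with (Z)-2-ethoxyvinyllithium, then unmasking and oxidation of C7–OH. Pyranone ⇐ 6-endo-dig closure (O2–C3) of a β-hydroxy ynone.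
- Ynone ⇐ Weinreb amide + side-chain dienyne. The amide comes from an oxazolidinone syn aldol (C8–C8a) of a 3-(4-methoxybenzyloxy)propanoyl imide with O-triethylsilyl (S)-lactaldehyde. The dienyne comes from (S)-2-methylbutan-1-ol by Wittig and Horner–Wadsworth–Emmons olefinations.
- Ring order: pyran ring (O2, C1, C8a, C4a, C4, C3) first, in step 16; carbocycle second, in step 20.

Key step: step 20

Remark 1: the push–pull dienals 29, 30 and 31 are expected as C4a=C5 geometric isomers that interconvert through their O-protonated or hydrogen-bonded forms. They are written as the isomer with C6 cis to C8a, the only one that can cyclise; the other isomer is carried along.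

Remark 2: which enantiomer of the aminoindanol-derived triazolium salt reinforces the substrate's own facial bias cannot be fixed on paper. Both are commercial, and the salt is used as the enantiomer that proves matched.

## Route

Step 1
Reactants: 1 3-bromo-1-(trimethylsilyl)prop-1-yne
Product: 2 diethyl [3-(trimethylsilyl)prop-2-yn-1-yl]phosphonate
Conditions: P(OEt)3 (neat), 110 °C
Reagents that add atoms: triethyl phosphite, CCOP(OCC)OCC
Why: Michaelis–Arbuzov reaction, in which the phosphite displaces the primary propargylic bromide and bromide then dealkylates the phosphonium ion.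

Step 2
Reactants: 3 (S)-2-methylbutan-1-ol
Product: 5 ethyl (S,E)-2,4-dimethylhex-2-enoate, via (S)-2-methylbutanal 4 (not isolated)
Conditions: TEMPO (10 mol %), PhI(OAc)2, CH2Cl2, rt; then Ph3P=C(CH3)CO2Et, rt
Reagents that add atoms: ethyl 2-(triphenylphosphoranylidene)propanoate, CCOC(=O)C(C)=P(c1ccccc1)(c1ccccc1)c1ccccc1
Why: Oxoammonium oxidation without base gives the epimerisable aldehyde, which is trapped in the same flask by an E-selective Wittig reaction of the stabilised ylide, so the stereocentre from 3 should be kept.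

Step 3
Reactants: 5 ethyl (S,E)-2,4-dimethylhex-2-enoate
Product: 6 (S,E)-2,4-dimethylhex-2-en-1-ol
Conditions: i-Bu2AlH, CH2Cl2, −78 °C; aq. KNaC4H4O6 work-up
Reagents that add atoms: none
Why: Hydride 1,2-reduction of the enoate by DIBAL-H should give the allylic alcohol without touching the alkene.

Step 4
Reactants: 6 (S,E)-2,4-dimethylhex-2-en-1-ol
Product: 7 (S,E)-2,4-dimethylhex-2-enal
Conditions: MnO2 (activated), CH2Cl2, rt
Reagents that add atoms: none
Why: Selective allylic oxidation with MnO2 under neutral conditions should leave the alkene geometry and the γ-stereocentre intact.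

Step 5
Reactants: 2 diethyl [3-(trimethylsilyl)prop-2-yn-1-yl]phosphonate; 7 (S,E)-2,4-dimethylhex-2-enal
Product: 10 (3E,5E,7S)-5,7-dimethylnona-3,5-dien-1-yne, via lithiated phosphonate 8 (not isolated), via silyl dienyne 9 (not isolated)
Conditions: 2, LiN(SiMe3)2, THF, −78 °C; 7, −78 → 0 °C; then K2CO3 (cat.), MeOH, rt
Reagents that add atoms: lithium bis(trimethylsilyl)amide, [Li]N([Si](C)(C)C)[Si](C)(C)C (its lithium stays in 8 only)
Why: Horner–Wadsworth–Emmons olefination with the propargyl phosphonate anion should be E-selective, and methanolysis then cleaves the C(sp)–Si bond.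

Step 6
Reactants: 11 ethyl (S)-lactate
Product: 12 ethyl (S)-2-[(triethylsilyl)oxy]propanoate
Conditions: Et3SiCl, imidazole, CH2Cl2, 0 °C → rt
Reagents that add atoms: chlorotriethylsilane, CC[Si](CC)(CC)Cl
Why: Standard silylation of a secondary alcohol; the triethylsilyl group is chosen so that the C7 oxygen can later be freed beside a tert-butyldimethylsilyl ether at C8.

Step 7
Reactants: 12 ethyl (S)-2-[(triethylsilyl)oxy]propanoate
Product: 13 (S)-2-[(triethylsilyl)oxy]propanal
Conditions: i-Bu2AlH, CH2Cl2, −78 °C; aq. KNaC4H4O6 work-up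
Reagents that add atoms: none
Why: Partial reduction of the ester by DIBAL-H stops at the aluminium hemiacetal at low temperature, and the α-silyloxy aldehyde is used at once to avoid epimerisation.

Step 8
Reactants: 14 propane-1,3-diol
Product: 15 3-[(4-methoxybenzyl)oxy]propan-1-ol
Conditions: NaH (1 equiv), 4-MeOC6H4CH2Cl, n-Bu4NI (cat.), THF, 0 °C → rt (diol in excess)
Reagents that add atoms: 4-methoxybenzyl chloride, COc1ccc(CCl)cc1
Why: Williamson mono-etherification of a symmetrical diol used in excess.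

Step 9
Reactants: 15 3-[(4-methoxybenzyl)oxy]propan-1-ol
Product: 16 3-[(4-methoxybenzyl)oxy]propanoic acid
Conditions: TEMPO (cat.), PhI(OAc)2, MeCN/H2O, rt
Reagents that add atoms: water, O
Why: Oxoammonium oxidation in aqueous medium takes the primary alcohol through the aldehyde hydrate to the acid and leaves the benzylic ether alone.

Step 10
Reactants: 16 3-[(4-methoxybenzyl)oxy]propanoic acid; 17 (R)-4-benzyloxazolidin-2-one
Product: 19 (R)-4-benzyl-3-{3-[(4-methoxybenzyl)oxy]propanoyl}oxazolidin-2-one, via mixed pivalic anhydride 18 (not isolated)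
Conditions: t-BuCOCl, Et3N, THF, −20 °C; then 17, LiCl, −20 °C → rt
Reagents that add atoms: pivaloyl chloride, CC(C)(C)C(=O)Cl (its atoms stay in 18 only)
Why: N-Acylation of the oxazolidinone through the mixed anhydride, with LiCl activation, occurs at the less hindered carbonyl.

Step 11
Reactants: 19 (R)-4-benzyl-3-{3-[(4-methoxybenzyl)oxy]propanoyl}oxazolidin-2-one; 13 (S)-2-[(triethylsilyl)oxy]propanal
Product: 21 (R)-4-benzyl-3-[(2R,3R,4S)-3-hydroxy-2-{[(4-methoxybenzyl)oxy]methyl}-4-[(triethylsilyl)oxy]pentanoyl]oxazolidin-2-one, via dibutylboron Z-enolate 20 (not isolated)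
Conditions: n-Bu2BOTf, i-Pr2NEt, CH2Cl2, −78 → 0 °C; 13, −78 → 0 °C; then pH 7 buffer (NaH2PO4/Na2HPO4), MeOH, H2O2, 0 °C
Reagents that add atoms: dibutylboron triflate, CCCCB(CCCC)OS(=O)(=O)C(F)(F)F (its boron stays in 20 only)
Why: Evans syn aldol through a Zimmerman–Traxler chair in which the (R)-auxiliary fixes the enolate face and so sets C8a and C8 (2R,3R), and the (S)-aldehyde is the matched partner because a Z-enolate adds to an α-silyloxy aldehyde in the polar Felkin–Anh (3,4-anti) sense.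

Step 12
Reactants: 21 aldol adduct
Product: 22 (2R,3R,4S)-3-hydroxy-N-methoxy-2-{[(4-methoxybenzyl)oxy]methyl}-N-methyl-4-[(triethylsilyl)oxy]pentanamide
Conditions: MeONHMe·HCl, AlMe3, CH2Cl2, −20 → 0 °C; aq. KNaC4H4O6 work-up
Reagents that add atoms: N,O-dimethylhydroxylamine hydrochloride, Cl.CNOC
Why: Weinreb transamidation, in which the aluminium amide is delivered to the exocyclic carbonyl by the aluminium alkoxide of the free β-hydroxyl and the auxiliary is released.

Step 13
Reactants: 22 hydroxy Weinreb amide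
Product: 23 (2R,3R,4S)-3-[(tert-butyldimethylsilyl)oxy]-N-methoxy-2-{[(4-methoxybenzyl)oxy]methyl}-N-methyl-4-[(triethylsilyl)oxy]pentanamide
Conditions: t-BuMe2SiOTf, 2,6-lutidine, CH2Cl2, −78 → 0 °C
Reagents that add atoms: tert-butyldimethylsilyl triflate, CC(C)(C)[Si](C)(C)OS(=O)(=O)C(F)(F)F
Why: Silylation of the hindered C8 hydroxyl with a silyl triflate and a non-nucleophilic base should not disturb the triethylsilyl ether.

Step 14
Reactants: 10 (3E,5E,7S)-5,7-dimethylnona-3,5-dien-1-yne; 23 silylated Weinreb amide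
Product: 25 (2S,3R,4R,8E,10E,12S)-3-[(tert-butyldimethylsilyl)oxy]-4-{[(4-methoxybenzyl)oxy]methyl}-10,12-dimethyl-2-[(triethylsilyl)oxy]tetradeca-8,10-dien-6-yn-5-one, via lithium acetylide 24 (not isolated)
Conditions: 10, n-BuLi, THF, −78 °C; then 23, −78 → 0 °C; AcOH quench at −78 °C
Reagents that add atoms: n-butyllithium, [Li]CCCC (its lithium stays in 24 only)
Why: Acetylide addition to a Weinreb amide stops at the chelated tetrahedral intermediate, so the ynone forms only on the acidic quench and the α-stereocentre is not exposed to base as a ketone.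

Step 15
Reactants: 25 ynone
Product: 26 (2S,3R,4R,8E,10E,12S)-3-[(tert-butyldimethylsilyl)oxy]-4-(hydroxymethyl)-10,12-dimethyl-2-[(triethylsilyl)oxy]tetradeca-8,10-dien-6-yn-5-one
Conditions: DDQ, CH2Cl2/pH 7 buffer (NaH2PO4/Na2HPO4), 0 °C, dark
Reagents that add atoms: none
Why: Oxidative cleavage of the 4-methoxybenzyl ether by DDQ is carried out here, where the π-system is an electron-poor dienynone and the silyl ethers are buffered.

Step 16
Reactants: 26 β-hydroxy ynone
Product: 27 (3R)-3-[(1R,2S)-1-[(tert-butyldimethylsilyl)oxy]-2-[(triethylsilyl)oxy]propyl]-6-[(1E,3E,5S)-3,5-dimethylhepta-1,3-dien-1-yl]-2,3-dihydro-4H-pyran-4-one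
Conditions: Ph3PAuCl (5 mol %), AgOTf (5 mol %), CH2Cl2, rt, dark
Reagents that add atoms: none
Why: π-Acid activation of the ynone by Ph3PAu+ lets the primary hydroxyl attack the β-alkyne carbon in a 6-endo-dig oxa-Michael closure (O2–C3), and the absence of base avoids β-elimination and retro-aldol cleavage and leaves C8a untouched.

Step 17
Reactants: 27 dihydropyranone
Product: 29 2-{(3R)-3-[(1R,2S)-1-[(tert-butyldimethylsilyl)oxy]-2-[(triethylsilyl)oxy]propyl]-6-[(1E,3E,5S)-3,5-dimethylhepta-1,3-dien-1-yl]-2,3-dihydro-4H-pyran-4-ylidene}acetaldehyde (CHO drawn cis to pyran C3), via ethoxyvinyl carbinol 28 (not isolated)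
Conditions: (Z)-BrCH=CHOEt, t-BuLi (2 equiv), THF, −78 °C; then 27, −78 °C; then 0.5 M HCl, THF, 0 °C, short contact
Reagents that add atoms: (Z)-1-bromo-2-ethoxyethene, Br/C=C\OCC; water, O
Why: 1,2-Addition of (Z)-2-ethoxyvinyllithium to the vinylogous-ester carbonyl (as in Stork–Danheiser additions) gives a doubly allylic tertiary carbinol; acid ionises it, water adds at the ethoxy-bearing carbon and ethanol is lost, which gives the two-carbon-homologated enal conjugated to the ring enol ether, with the C4a=C5 geometry under thermodynamic control (remark 1).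

Step 18
Reactants: 29 bis-silylated dienal
Product: 30 2-{(3R)-3-[(1R,2S)-1-[(tert-butyldimethylsilyl)oxy]-2-hydroxypropyl]-6-[(1E,3E,5S)-3,5-dimethylhepta-1,3-dien-1-yl]-2,3-dihydro-4H-pyran-4-ylidene}acetaldehyde
Conditions: HF·pyridine, pyridine, THF, 0 °C, dark
Reagents that add atoms: none
Why: Buffered, non-aqueous fluoride cleaves the secondary triethylsilyl ether far faster than the hindered tert-butyldimethylsilyl ether and should spare the acid-sensitive dienol ether.

Step 19
Reactants: 30 hydroxy dienal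
Product: 31 2-{(3R)-3-[(1R)-1-[(tert-butyldimethylsilyl)oxy]-2-oxopropyl]-6-[(1E,3E,5S)-3,5-dimethylhepta-1,3-dien-1-yl]-2,3-dihydro-4H-pyran-4-ylidene}acetaldehyde
Conditions: Dess–Martin periodinane, pyridine, CH2Cl2, 0 °C → rt, dark
Reagents that add atoms: none
Why: Dess–Martin oxidation of the C7 carbinol to the methyl ketone under buffered neutral conditions should not touch the aldehyde, the polyene or the C8 stereocentre.

Step 20
Reactants: 31 keto-dienal
Product: 32 (7R,8R,8aR)-8-[(tert-butyldimethylsilyl)oxy]-3-[(1E,3E,5S)-3,5-dimethylhepta-1,3-dien-1-yl]-7-hydroxy-7-methyl-8,8a-dihydro-1H-isochromen-6(7H)-one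
Conditions: cis-2-(pentafluorophenyl)-5a,10b-dihydro-4H,6H-indeno[2,1-b][1,2,4]triazolo[4,3-d][1,4]oxazin-2-ium tetrafluoroborate (20 mol %, matched enantiomer), Et3N (1 equiv), catechol (1 equiv), toluene, 23 → 40 °C, argon, dark
Reagents that add atoms: none
Why: The carbene freed from the triazolium salt by Et3N adds to the C6 aldehyde, proton transfer (shuttled by catechol) gives the hydroxy-enamine, its C6 attacks the C7 ketone, and collapse of the adduct releases the carbene and the α-ketol. The closest known reaction is the triazolium-catalysed intramolecular aldehyde–ketone crossed benzoin that gives six-membered tertiary α-ketols, and the catechol-assisted acyl-anion (Stetter) chemistry of enals with N-pentafluorophenyl triazolium carbenes supports an unsaturated donor. The carbocycle (C4a, C5, C6, C7, C8, C8a) closes 6-exo-trig. C7 is set by the ketone face: with the C8 silyl ether pseudo-equatorial and anti to the incoming C6 (polar Felkin–Anh), the methyl group ends pseudo-equatorial and the new hydroxyl cis to the C8 oxygen, and the aminoindanol backbone of the catalyst is chosen to reinforce that face (remark 2). The step needs acyl-anion rather than homoenolate reactivity, secured by the fully substituted β-carbon C4a, and the aldehyde as the only donor, secured because a ketone cannot form the hydroxy-enamine. Only the isomer with C6 cis to C8a can close, so the hydrogen-bond donor and gentle warming are meant to keep the weak push–pull C4a=C5 bond equilibrating and drain both isomers into the product.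

Step 21
Reactants: 32 silylated α-ketol
Product: 33 (7R,8R,8aR)-3-[(1E,3E,5S)-3,5-dimethylhepta-1,3-dien-1-yl]-7,8-dihydroxy-7-methyl-8,8a-dihydro-1H-isochromen-6(7H)-one
Conditions: n-Bu4NF, AcOH (1:1), THF, 0 °C → rt, dark
Reagents that add atoms: none
Why: Fluoride desilylation buffered with acetic acid should free the C8 hydroxyl without base-induced α-ketol rearrangement or epimerisation at C8a.

Step 22
Reactants: 33 7,8-diol
Product: 34 8-acetyldechloroisochromophilone III, (7R,8R,8aR)-3-[(1E,3E,5S)-3,5-dimethylhepta-1,3-dien-1-yl]-7-hydroxy-7-methyl-6-oxo-6,7,8,8a-tetrahydro-1H-isochromen-8-yl acetate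
Conditions: Ac2O, pyridine, DMAP (cat.), CH2Cl2, 0 °C
Reagents that add atoms: acetic anhydride, CC(=O)OC(C)=O
Why: Nucleophile-catalysed acylation should take the secondary C8 hydroxyl much faster than the tertiary C7 hydroxyl of the α-ketol.

## Compound list

1 | 3-bromo-1-(trimethylsilyl)prop-1-yne | C[Si](C)(C)C#CCBr | starting material
2 | diethyl [3-(trimethylsilyl)prop-2-yn-1-yl]phosphonate | CCOP(=O)(CC#C[Si](C)(C)C)OCC | intermediate
3 | (S)-2-methylbutan-1-ol | CC[C@H](C)CO | starting material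
4 | (S)-2-methylbutanal (not isolated) | CC[C@H](C)C=O | intermediate
5 | ethyl (S,E)-2,4-dimethylhex-2-enoate | CC[C@H](C)/C=C(C)/C(=O)OCC | intermediate
6 | (S,E)-2,4-dimethylhex-2-en-1-ol | CC[C@H](C)/C=C(C)/CO | intermediate
7 | (S,E)-2,4-dimethylhex-2-enal | CC[C@H](C)/C=C(C)/C=O | intermediate
8 | lithiated phosphonate from 2 (not isolated) | [Li+].CCOP(=O)([CH-]C#C[Si](C)(C)C)OCC | intermediate
9 | trimethyl[(3E,5E,7S)-5,7-dimethylnona-3,5-dien-1-yn-1-yl]silane (not isolated) | CC[C@H](C)/C=C(C)/C=C/C#C[Si](C)(C)C | intermediate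
10 | (3E,5E,7S)-5,7-dimethylnona-3,5-dien-1-yne | CC[C@H](C)/C=C(C)/C=C/C#C | intermediate
11 | ethyl (S)-lactate | CCOC(=O)[C@H](C)O | starting material
12 | ethyl (S)-2-[(triethylsilyl)oxy]propanoate | CCOC(=O)[C@H](C)O[Si](CC)(CC)CC | intermediate
13 | (S)-2-[(triethylsilyl)oxy]propanal | O=C[C@H](C)O[Si](CC)(CC)CC | intermediate
14 | propane-1,3-diol | OCCCO | starting material
15 | 3-[(4-methoxybenzyl)oxy]propan-1-ol | COc1ccc(COCCCO)cc1 | intermediate
16 | 3-[(4-methoxybenzyl)oxy]propanoic acid | COc1ccc(COCCC(=O)O)cc1 | intermediate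
17 | (R)-4-benzyloxazolidin-2-one | O=C1N[C@H](Cc2ccccc2)CO1 | starting material
18 | 3-[(4-methoxybenzyl)oxy]propanoic pivalic anhydride (not isolated) | COc1ccc(COCCC(=O)OC(=O)C(C)(C)C)cc1 | intermediate
19 | (R)-4-benzyl-3-{3-[(4-methoxybenzyl)oxy]propanoyl}oxazolidin-2-one | COc1ccc(COCCC(=O)N2[C@H](Cc3ccccc3)COC2=O)cc1 | intermediate
20 | dibutylboron (Z)-enolate of 19 (not isolated) | CCCCB(CCCC)O/C(=C\COCc1ccc(OC)cc1)N1[C@H](Cc2ccccc2)COC1=O | intermediate
21 | (R)-4-benzyl-3-[(2R,3R,4S)-3-hydroxy-2-{[(4-methoxybenzyl)oxy]methyl}-4-[(triethylsilyl)oxy]pentanoyl]oxazolidin-2-one | O=C(N1[C@H](Cc2ccccc2)COC1=O)[C@H](COCc1ccc(OC)cc1)[C@@H](O)[C@H](C)O[Si](CC)(CC)CC | intermediate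
22 | (2R,3R,4S)-3-hydroxy-N-methoxy-2-{[(4-methoxybenzyl)oxy]methyl}-N-methyl-4-[(triethylsilyl)oxy]pentanamide | CON(C)C(=O)[C@H](COCc1ccc(OC)cc1)[C@@H](O)[C@H](C)O[Si](CC)(CC)CC | intermediate
23 | (2R,3R,4S)-3-[(tert-butyldimethylsilyl)oxy]-N-methoxy-2-{[(4-methoxybenzyl)oxy]methyl}-N-methyl-4-[(triethylsilyl)oxy]pentanamide | CON(C)C(=O)[C@H](COCc1ccc(OC)cc1)[C@@H](O[Si](C)(C)C(C)(C)C)[C@H](C)O[Si](CC)(CC)CC | intermediate
24 | lithium acetylide of 10 (not isolated) | CC[C@H](C)/C=C(C)/C=C/C#C[Li] | intermediate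
25 | (2S,3R,4R,8E,10E,12S)-3-[(tert-butyldimethylsilyl)oxy]-4-{[(4-methoxybenzyl)oxy]methyl}-10,12-dimethyl-2-[(triethylsilyl)oxy]tetradeca-8,10-dien-6-yn-5-one | CC[C@H](C)/C=C(C)/C=C/C#CC(=O)[C@H](COCc1ccc(OC)cc1)[C@@H](O[Si](C)(C)C(C)(C)C)[C@H](C)O[Si](CC)(CC)CC | intermediate
26 | (2S,3R,4R,8E,10E,12S)-3-[(tert-butyldimethylsilyl)oxy]-4-(hydroxymethyl)-10,12-dimethyl-2-[(triethylsilyl)oxy]tetradeca-8,10-dien-6-yn-5-one | CC[C@H](C)/C=C(C)/C=C/C#CC(=O)[C@H](CO)[C@@H](O[Si](C)(C)C(C)(C)C)[C@H](C)O[Si](CC)(CC)CC | intermediate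
27 | (3R)-3-[(1R,2S)-1-[(tert-butyldimethylsilyl)oxy]-2-[(triethylsilyl)oxy]propyl]-6-[(1E,3E,5S)-3,5-dimethylhepta-1,3-dien-1-yl]-2,3-dihydro-4H-pyran-4-one | CC[C@H](C)/C=C(C)/C=C/C1=CC(=O)[C@@H]([C@@H](O[Si](C)(C)C(C)(C)C)[C@H](C)O[Si](CC)(CC)CC)CO1 | intermediate
28 | 4-[(Z)-2-ethoxyvinyl]-4-hydroxy adduct of 27, both C4a epimers (not isolated) | CC[C@H](C)/C=C(C)/C=C/C1=CC(O)(/C=C\OCC)[C@@H]([C@@H](O[Si](C)(C)C(C)(C)C)[C@H](C)O[Si](CC)(CC)CC)CO1 | intermediate
29 | 2-{(3R)-3-[(1R,2S)-1-[(tert-butyldimethylsilyl)oxy]-2-[(triethylsilyl)oxy]propyl]-6-[(1E,3E,5S)-3,5-dimethylhepta-1,3-dien-1-yl]-2,3-dihydro-4H-pyran-4-ylidene}acetaldehyde, CHO cis to pyran C3 | CC[C@H](C)/C=C(C)/C=C/C1=C/C(=C/C=O)[C@@H]([C@@H](O[Si](C)(C)C(C)(C)C)[C@H](C)O[Si](CC)(CC)CC)CO1 | intermediate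
30 | 2-{(3R)-3-[(1R,2S)-1-[(tert-butyldimethylsilyl)oxy]-2-hydroxypropyl]-6-[(1E,3E,5S)-3,5-dimethylhepta-1,3-dien-1-yl]-2,3-dihydro-4H-pyran-4-ylidene}acetaldehyde, CHO cis to pyran C3 | CC[C@H](C)/C=C(C)/C=C/C1=C/C(=C/C=O)[C@@H]([C@@H](O[Si](C)(C)C(C)(C)C)[C@H](C)O)CO1 | intermediate
31 | 2-{(3R)-3-[(1R)-1-[(tert-butyldimethylsilyl)oxy]-2-oxopropyl]-6-[(1E,3E,5S)-3,5-dimethylhepta-1,3-dien-1-yl]-2,3-dihydro-4H-pyran-4-ylidene}acetaldehyde, CHO cis to pyran C3 (key-step precursor) | CC[C@H](C)/C=C(C)/C=C/C1=C/C(=C/C=O)[C@@H]([C@@H](O[Si](C)(C)C(C)(C)C)C(C)=O)CO1 | intermediate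
32 | (7R,8R,8aR)-8-[(tert-butyldimethylsilyl)oxy]-3-[(1E,3E,5S)-3,5-dimethylhepta-1,3-dien-1-yl]-7-hydroxy-7-methyl-8,8a-dihydro-1H-isochromen-6(7H)-one (key-step product) | CC[C@H](C)/C=C(C)/C=C/C1=CC2=CC(=O)[C@](C)(O)[C@H](O[Si](C)(C)C(C)(C)C)[C@H]2CO1 | intermediate
33 | (7R,8R,8aR)-3-[(1E,3E,5S)-3,5-dimethylhepta-1,3-dien-1-yl]-7,8-dihydroxy-7-methyl-8,8a-dihydro-1H-isochromen-6(7H)-one | CC[C@H](C)/C=C(C)/C=C/C1=CC2=CC(=O)[C@](C)(O)[C@H](O)[C@H]2CO1 | intermediate
34 | 8-acetyldechloroisochromophilone III | CC[C@H](C)/C=C(C)/C=C/C1=CC2=CC(=O)[C@](C)(O)[C@H](OC(C)=O)[C@H]2CO1 | target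

## Step count

Total: 22 steps. Longest linear sequence: 15 steps (steps 8–22, from propane-1,3-diol).

## Steps most likely to fail

**Step 20 (key step).** The aldehyde is a β,β-disubstituted, doubly vinylogous formate, so carbene addition and formation of the hydroxy-enamine may be slow. The C4a=C5 isomers may not equilibrate under the amine-buffered conditions, which would leave part of the material unable to reach the ketone. β-Protonation at C4a could drain the catalyst into redox side reactions.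

Fallback, from 27 back to 32: the carbocycle would be closed at C4a=C5 by an aldol condensation, with C7 set by Felkin–Anh addition to an acyclic ketone. Buffered HF·pyridine would free the C7 hydroxyl of 27 to give the hydroxy pyranone F1. Dess–Martin oxidation would give the methyl ketone F2. 1-Ethoxyvinyllithium (ethyl vinyl ether, t-BuLi, THF, −78 °C) should add to the more electrophilic α-silyloxy ketone, anti to the C8 silyl ether, to give the enol ether carbinol F3. Dilute acid would unmask the α-hydroxy diketone F4. Its C6 methyl ketone enolate (KOt-Bu, t-BuOH/THF, 0 °C) would then attack the C4a carbonyl of the pyranone, and loss of water would give 32.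

**Step 17.** The basic vinyllithium may enolise the pyranone at C8a instead of adding, with β-elimination of the C8 silyloxy group or of the ring oxygen. During the acid treatment the ring enol ether may hydrolyse and re-close the other way, or C8a may epimerise through the cation.

Fallback, from 27 back to 29: the two carbons would be added as a nitrile. Peterson olefination of 27 with lithiated (trimethylsilyl)acetonitrile (LDA, THF, −78 °C), a far less basic nucleophile, would give the pyranylidene acetonitrile F5. Reduction with i-Bu2AlH at −78 °C and brief acidic hydrolysis of the aluminium imine would give dienal 29.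

**Step 16.** The β-hydroxy ynone may dehydrate or lose formaldehyde by retro-aldol cleavage before it cyclises, or the triethylsilyl ether may be lost to adventitious triflic acid.

Fallback, from 23 and 7 back to 27: the pyranone would be made by cyclodehydration of a β-diketone instead of alkyne activation. Wittig reaction of 7 with 1-(triphenylphosphoranylidene)propan-2-one would give the dienone F6. Its kinetic lithium enolate (LDA, THF, −78 °C) would be acylated by Weinreb amide 23 to give the β-diketone F7. DDQ would remove the 4-methoxybenzyl group to give the hydroxy diketone F8, which should cyclise with loss of water (pyridinium p-toluenesulfonate, benzene, warm) to 27.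

## Further compounds

F1 | step 20 | (3R)-3-[(1R,2S)-1-[(tert-butyldimethylsilyl)oxy]-2-hydroxypropyl]-6-[(1E,3E,5S)-3,5-dimethylhepta-1,3-dien-1-yl]-2,3-dihydro-4H-pyran-4-one | CC[C@H](C)/C=C(C)/C=C/C1=CC(=O)[C@@H]([C@@H](O[Si](C)(C)C(C)(C)C)[C@H](C)O)CO1
F2 | step 20 | (3R)-3-[(1R)-1-[(tert-butyldimethylsilyl)oxy]-2-oxopropyl]-6-[(1E,3E,5S)-3,5-dimethylhepta-1,3-dien-1-yl]-2,3-dihydro-4H-pyran-4-one | CC[C@H](C)/C=C(C)/C=C/C1=CC(=O)[C@@H]([C@@H](O[Si](C)(C)C(C)(C)C)C(C)=O)CO1
F3 | step 20 | (3R)-3-[(1R,2R)-1-[(tert-butyldimethylsilyl)oxy]-3-ethoxy-2-hydroxy-2-methylbut-3-en-1-yl]-6-[(1E,3E,5S)-3,5-dimethylhepta-1,3-dien-1-yl]-2,3-dihydro-4H-pyran-4-one | CC[C@H](C)/C=C(C)/C=C/C1=CC(=O)[C@@H]([C@@H](O[Si](C)(C)C(C)(C)C)[C@@](C)(O)C(=C)OCC)CO1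
F4 | step 20 | (3R)-3-[(1R,2R)-1-[(tert-butyldimethylsilyl)oxy]-2-hydroxy-2-methyl-3-oxobutyl]-6-[(1E,3E,5S)-3,5-dimethylhepta-1,3-dien-1-yl]-2,3-dihydro-4H-pyran-4-one | CC[C@H](C)/C=C(C)/C=C/C1=CC(=O)[C@@H]([C@@H](O[Si](C)(C)C(C)(C)C)[C@@](C)(O)C(C)=O)CO1
F5 | step 17 | 2-{(3R)-3-[(1R,2S)-1-[(tert-butyldimethylsilyl)oxy]-2-[(triethylsilyl)oxy]propyl]-6-[(1E,3E,5S)-3,5-dimethylhepta-1,3-dien-1-yl]-2,3-dihydro-4H-pyran-4-ylidene}acetonitrile | CC[C@H](C)/C=C(C)/C=C/C1=C/C(=C/C#N)[C@@H]([C@@H](O[Si](C)(C)C(C)(C)C)[C@H](C)O[Si](CC)(CC)CC)CO1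
F6 | step 16 | (3E,5E,7S)-5,7-dimethylnona-3,5-dien-2-one | CC[C@H](C)/C=C(C)/C=C/C(C)=O
F7 | step 16 | (2S,3R,4R,9E,11E,13S)-3-[(tert-butyldimethylsilyl)oxy]-4-{[(4-methoxybenzyl)oxy]methyl}-11,13-dimethyl-2-[(triethylsilyl)oxy]pentadeca-9,11-diene-5,7-dione | CC[C@H](C)/C=C(C)/C=C/C(=O)CC(=O)[C@H](COCc1ccc(OC)cc1)[C@@H](O[Si](C)(C)C(C)(C)C)[C@H](C)O[Si](CC)(CC)CC
F8 | step 16 | (2S,3R,4R,9E,11E,13S)-3-[(tert-butyldimethylsilyl)oxy]-4-(hydroxymethyl)-11,13-dimethyl-2-[(triethylsilyl)oxy]pentadeca-9,11-diene-5,7-dione | CC[C@H](C)/C=C(C)/C=C/C(=O)CC(=O)[C@H](CO)[C@@H](O[Si](C)(C)C(C)(C)C)[C@H](C)O[Si](CC)(CC)CC
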